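**Remarks before the route**

- Locants: ring C1 carries the carboxyl group, C2 and C4 the hydroxyl groups, C6 the side chain. The chain runs from C1' (benzylic CH2) through C2' (the acetoxy-bearing stereocentre) to C13' (CH2OH). Compounds are numbered 1–19 as in the steps and the compound list.
- Assumption: a ketoreductase from a commercial screening panel accepts ketone 16 and delivers hydride to the Si face of C2'. Such panels hold enzymes of both facial preferences, and the configuration of 17 is to be confirmed by Mosher ester analysis before it is carried on.

## Analysis of the target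

The target 19 is a β-resorcylic acid (2,4-dihydroxybenzoic acid) whose C6 carries an unbranched thirteen-carbon chain with an acetoxy group at C2' and a primary hydroxyl at C13'. There is a single stereocentre, C2', of (R) configuration (OAc > C1' > C3' > H). No relative stereochemistry has to be controlled, but C2' is flanked by two methylene groups, which offers a reagent little to tell its faces apart. The benzene ring is 1,2,3,5-tetrasubstituted, with the carboxyl carbon wedged between the C2 oxygen and the C6 alkyl group. The free salicylic-type acid decarboxylates on heating or in strong acid, and the secondary acetate does not tolerate base or nucleophiles. The C2' oxygen lies within reach of the carboxyl carbon, so a six-membered lactone threatens whenever C2'–OH is free while the carboxyl is esterified or activated. The synthesis is therefore hard in three ways: placing carbon substituents on the adjacent carbons C1 and C6 without regioisomers, setting the remote stereocentre, and ending with a neutral deprotection after the acetate is in place. The strategy rests on one feature: C6 (carbon substituent) and C1 (carboxyl) are neighbours and C2–O stands next to C1, which is the pattern left when a carbon nucleophile and then an electrophile add to the two carbons of a 3,5-dioxygenated benzyne such as 11.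

## Retrosynthetic reasoning

**19 to 18.** The last disconnection removes four benzyl groups: the ether O–CH2Ph bonds at C2–O, C4–O and C13'–O, and the ester O–CH2Ph bond. All hydroxyls and the carboxyl are then released together by neutral hydrogenolysis, which spares the C2' acetate (on a homobenzylic, not a benzylic, carbon) and the decarboxylation-prone acid. The forward step has only to cleave benzylic C–O bonds.

**18 to 17 to 16.** The acetyl–O bond at C2' is cut, then the C2'–H bond, which leads to ketone 16. The stereocentre is traced to a face-selective carbonyl reduction because C2' arrives from the key step as a trigonal carbon. The forward steps must deliver hydride to the Si face of C2' and cap the hydroxyl at once, since the free C2'–OH of 17 can attack the ortho ester carbonyl. Keeping C2' as a ketone until then, and the carboxyl as a doubly ortho-substituted ester, confines that danger to the single intermediate 17.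

**16 to 14 to 13.** The C2' carbonyl is traced back to the methylidene group of 14, and the benzyl ester to acid 13. The extra carbon is the price of using an allyl nucleophile in the key step: it makes the side-chain reagent a 2-substituted allyl unit with two identical termini. The forward steps are an esterification by carboxylate alkylation (no acyl substitution at the hindered acid) and the oxidative cleavage of the only C=C bond.

**13 to 2 + 8 + 9.** The central disconnection cuts two bonds on adjacent ring carbons, C6–C1' and C1–CO2H. With both removed, C1 and C6 become the two carbons of aryne 11, which 2 provides after ortho-metalation and loss of fluoride. The whole side-chain skeleton (8) and the carboxyl carbon (9) are thus attached in one operation to a ring whose oxygens are already in place, and no electrophilic substitution of the electron-rich ring is needed. The forward reaction must bond the allyl carbon of 8 to the aryne carbon remote from the flanking oxygen (future C6) and leave the metal on the carbon next to it (future C1), where 9 is captured.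

**8 to 7 to 4 + 5, and 4 to 3.** Reagent 8 comes from allylic chloride 7 by metal insertion. Chloride 7 is cut at C3'–C4', between the allyl unit and the ten-carbon chain, which gives the symmetrical dichloride 5 and bromide 4. Mono-substitution of 5 gives one product whether attack is direct or allyl-transposed, and the surviving C–Cl bond is the handle for 8. Bromide 4 comes from 3 by O-benzylation, so that this oxygen is also unmasked in the final hydrogenolysis.

**2 to 1.** The two aryl C–O bonds of 2 are cut to reveal 1. Two of its three equivalent fluorides are replaced by benzyloxy groups, and the third remains as the leaving group for aryne formation.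

## Alternatives that were turned down

**Alternative 1:** The benzene ring is disconnected at C1–C6.
- Forward key step: the diketo-dioxinone A2, 6-[(6R)-17-(benzyloxy)-6-(tert-butyldimethylsilyloxy)-2,4-dioxoheptadecyl]-2,2-dimethyl-4H-1,3-dioxin-4-one, is heated with the alcohol that ends as the ester group. Cycloreversion, capture of the ketene carbon, aldol closure between C1 and the C6 carbonyl and dehydration would give resorcylate A1, benzyl 6-[(2R)-13-(benzyloxy)-2-(tert-butyldimethylsilyloxy)tridecyl]-2,4-dihydroxybenzoate.
- For it: the substitution pattern is programmed by the chain, so no regiochemical question arises. The C2' stereocentre comes from a β-hydroxy acid unit, for which asymmetric hydrogenation of the β-keto ester is far more dependable than reduction of ketone 16. On stereocontrol this alternative is the stronger.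
- Against it: A2 needs a long linear assembly through polycarbonyl intermediates that enolise and self-condense. In the open-chain stage the C2' silyloxy group is β to the C6 carbonyl, so E1cB elimination competes with the aldol closure and would erase the stereocentre. A1 carries two free phenols and a silyl ether where the acetate is needed, so phenol protection, desilylation (fluoride beside an ortho ester invites lactonisation) and acetylation must follow.
- Comparison: the chosen route starts from an arene with its oxygens in place and forms two bonds in one flask, with fewer and sturdier intermediates. It gives up the early, secure stereocentre.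

**Alternative 2:** The disconnection is at C2'–C3' and at the acetyl O–C2' bond.
- Forward key step: aldehyde A4, benzyl 2,4-bis(benzyloxy)-6-(2-oxoethyl)benzoate, is converted with an acetyl halide into the racemic α-bromoalkyl acetate A6, benzyl 6-(2-acetoxy-2-bromoethyl)-2,4-bis(benzyloxy)benzoate. NiBr2·glyme, a chiral bis(oxazoline) and a hydrosilane would then couple A6 with the terminal alkene A5, [(undec-10-en-1-yloxy)methyl]benzene, to give A3, benzyl 6-[(2R)-2-acetoxy-13-(benzyloxy)tridecyl]-2,4-bis(benzyloxy)benzoate, which is identical with compound 18.
- For it: stereocentre and acetate are created together under catalyst control, from a racemate. A free C2' hydroxyl never exists, so the lactonisation risk of steps 8 and 9 disappears; on this point it is stronger. A3 is one hydrogenolysis from the target.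
- Against it: the tetrasubstituted arene must still be built first, and A4 is its most fragile form. An arylacetaldehyde with an ortho ester enolises easily, can close onto the ester by enol lactonisation, and self-condenses under the acidic conditions of bromoacetate formation. Nickel hydride chain-walking on A5 can also give branched isomers.
- Comparison: the step count is similar, because the ring has to be made either way. The chosen route keeps C2' as a stable ketone and uses well-understood operations, at the price of a less elegantly controlled stereo step.

**Alternative 3:** The ring is disconnected at C1–C2 and C5–C6.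
- Forward key step: silyloxy diene A8, trimethyl[(2,2-dimethyl-4-methylidene-4H-1,3-dioxin-6-yl)oxy]silane, and ynoate A9, benzyl (5R)-5-acetoxy-16-(benzyloxy)hexadec-2-ynoate, undergo [4+2] cycloaddition. Extrusion of the acetonide carbon as its ketone and loss of the silyl group as silanol would aromatise the adduct to A7, benzyl 6-[(2R)-2-acetoxy-13-(benzyloxy)tridecyl]-2,4-dihydroxybenzoate.
- For it: it is highly convergent, and the regiochemistry is electronically matched (the nucleophilic CH2 terminus of A8 meets the β-carbon of A9, the future C6). The stereocentre is made early in A9 from an enantiopure terminal epoxide or β-hydroxy ester. A7 already has free phenols and the acetate, so one hydrogenolysis ends the route. It is shorter, and surer in stereochemistry, than the chosen route.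
- Against it: a β-alkyl ynoate activated by one ester is a sluggish dienophile. At the temperatures needed, the heat- and moisture-sensitive ketene acetal A8 degrades, the homopropargylic acetate of A9 can eliminate, and the alkyne can isomerise to an allene. The acetate and the stereocentre must pass through this harshest step.
- Comparison: the weak point is the ring-forming step itself, whereas the chosen key step is a known reaction type on exactly this oxygenation pattern. The chosen route offers a dependable arene construction from cheap achiral fragments and accepts a late asymmetric reduction in return.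

Key step: step 5

## Route

Step 1
Reactants: 1 1,3,5-trifluorobenzene
Product: 2 1,3-bis(benzyloxy)-5-fluorobenzene
Conditions: BnOH (2.1 equiv), KOt-Bu (2.1 equiv), NMP, 0 → 25 °C, then 90 °C
Reagents that add atoms: benzyl alcohol, OCc1ccccc1
Why: Nucleophilic aromatic substitution by addition–elimination; each C–F of 1 is activated by two meta fluorines. After two displacements the last C–F has only meta alkoxy neighbours, so the third substitution is slower and the stoichiometry should stop the reaction at 2.

Step 2
Reactants: 3 10-bromodecan-1-ol
Product: 4 {[(10-bromodecyl)oxy]methyl}benzene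
Conditions: BnOC(=NH)CCl3 (1.3 equiv), TfOH (5 mol%), CH2Cl2/cyclohexane, 0 → 25 °C
Reagents that add atoms: benzyl 2,2,2-trichloroacetimidate, N=C(OCc1ccccc1)C(Cl)(Cl)Cl
Why: Acid-catalysed O-benzylation with the trichloroacetimidate transfers a benzyl cation to the neutral alcohol. No alkoxide is formed, so Williamson displacement of the primary bromide cannot compete.

Step 3
Reactants: 4 {[(10-bromodecyl)oxy]methyl}benzene; 5 3-chloro-2-(chloromethyl)prop-1-ene
Product: 7 {[(13-chloro-12-methylidenetridecyl)oxy]methyl}benzene, via alkylmagnesium bromide 6 (not isolated)
Conditions: Mg, I2 (cat.), THF, 40 °C; then added slowly to 5 (3 equiv), CuI (5 mol%), THF, −20 → 0 °C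
Reagents that add atoms: none
Why: Grignard formation followed by copper-catalysed allylic substitution, forming C3'–C4'. Because 5 is symmetrical, SN2 and SN2' attack give the same allylic chloride, and inverse addition to excess 5 should limit a second substitution.

Step 4
Reactants: 7 {[(13-chloro-12-methylidenetridecyl)oxy]methyl}benzene
Product: 8 {2-[11-(benzyloxy)undecyl]prop-2-en-1-yl}magnesium chloride (THF solution, titrated and used at once)
Conditions: Mg turnings (6 equiv, I2-activated), THF, −15 → 0 °C, slow addition of dilute 7
Reagents that add atoms: magnesium, [Mg]
Why: Insertion of magnesium into the allylic C–Cl bond (Grignard formation). Low temperature, dilution and a large metal surface keep 7 scarce in the presence of 8 and so restrain Wurtz coupling; the benzyl ether is inert.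

Step 5
Reactants: 2 1,3-bis(benzyloxy)-5-fluorobenzene; 8 {2-[11-(benzyloxy)undecyl]prop-2-en-1-yl}magnesium chloride; 9 carbon dioxide
Product: 13 2,4-bis(benzyloxy)-6-[13-(benzyloxy)-2-methylidenetridecyl]benzoic acid, via aryllithium 10 (not isolated), via aryne 11 (not isolated), via arylmagnesium chloride 12 (not isolated)
Conditions: 2, n-BuLi (1.05 equiv), THF, −78 °C; 8 (1.4 equiv), −78 → 20 °C; CO2 (gas), 0 °C; cold 1 M HCl to pH 3
Reagents that add atoms: none
Why: n-BuLi removes the ring proton of 2 that is flanked by fluorine and a benzyloxy group (directed ortho-lithiation, faster at −78 °C than benzylic deprotonation of the ethers) to give 10, which on warming expels LiF and becomes aryne 11. Reagent 8, already present, adds its allyl carbon across the strained triple bond (carbomagnesiation) to give 12, and CO2 then carboxylates the aryl–magnesium bond; the closest known reaction type is the three-component coupling of 3,5-dimethoxybenzyne, generated the same way from the fluoroarene, with 2-methylallylmagnesium chloride and CO2. Two bonds are formed, C6–C1' and C1–CO2H; no ring is closed and no stereocentre is created. The selectivity the step needs is regiochemical: carbon must bond to the aryne carbon remote from the flanking oxygen. This is secured by the C–O bond next to the triple bond, whose inductive pull distorts 11 so that attack occurs at the distal carbon and the developing carbanion sits ortho to oxygen, where it is stabilised and where the benzyloxy oxygen can coordinate magnesium; the second benzyloxy group, meta to the site of attack, does not oppose this. Allyl regiochemistry needs no control because both termini of 8 are CH2 groups, so direct and transposed attack give the same skeleton. Excess CO2 and a cold, weakly acidic work-up are specified because 12 is doubly ortho-substituted and because strong acid could add the new carboxyl group across the methylidene.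

Step 6
Reactants: 13 2,4-bis(benzyloxy)-6-[13-(benzyloxy)-2-methylidenetridecyl]benzoic acid
Product: 14 benzyl 2,4-bis(benzyloxy)-6-[13-(benzyloxy)-2-methylidenetridecyl]benzoate
Conditions: BnBr (1.2 equiv), K2CO3 (1.5 equiv), DMF, 25 °C
Reagents that add atoms: benzyl bromide, BrCc1ccccc1
Why: SN2 O-alkylation of the carboxylate, which, unlike acyl substitution, is not slowed by the two ortho substituents. Acid by-products from surplus Grignard reagent are esterified too and should separate by chromatography at this stage.

Step 7
Reactants: 14 benzyl 2,4-bis(benzyloxy)-6-[13-(benzyloxy)-2-methylidenetridecyl]benzoate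
Product: 16 benzyl 2,4-bis(benzyloxy)-6-[13-(benzyloxy)-2-oxotridecyl]benzoate, via vicinal diol 15 (not isolated)
Conditions: OsO4 (2 mol%), NaIO4 (4 equiv), 2,6-lutidine (2 equiv), 1,4-dioxane/H2O (3:1), 25 °C
Reagents that add atoms: sodium periodate, [Na+].[O-]I(=O)(=O)=O (terminal oxidant; its oxygen reaches the substrate through osmium tetroxide, O=[Os](=O)(=O)=O)
Why: Lemieux–Johnson oxidation: osmium-catalysed dihydroxylation of the only alkene gives diol 15, which periodate cleaves to the C2' ketone and formaldehyde. Lutidine keeps the medium near neutral, so the enolisable benzylic ketone should not condense with the ortho ester; arene and benzyl groups are inert.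

Step 8
Reactants: 16 benzyl 2,4-bis(benzyloxy)-6-[13-(benzyloxy)-2-oxotridecyl]benzoate
Product: 17 benzyl 2,4-bis(benzyloxy)-6-[(2R)-13-(benzyloxy)-2-hydroxytridecyl]benzoate
Conditions: (R)-selective ketoreductase, NADP+ (cat.), i-PrOH, phosphate buffer pH 7.0/toluene, 30 °C
Reagents that add atoms: none
Why: Enzymatic carbonyl reduction with cofactor recycling by isopropanol; the binding pocket distinguishes the arylmethyl arm from the n-alkyl arm by shape, which a small-molecule reagent cannot do for two CH2 groups. Hydride delivery from NADPH to the Si face of C2' sets the (R) configuration, and the neutral medium forms no alkoxide, so esters and ethers should survive.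

Step 9
Reactants: 17 benzyl 2,4-bis(benzyloxy)-6-[(2R)-13-(benzyloxy)-2-hydroxytridecyl]benzoate
Product: 18 benzyl 6-[(2R)-2-acetoxy-13-(benzyloxy)tridecyl]-2,4-bis(benzyloxy)benzoate
Conditions: Ac2O (3 equiv), pyridine, DMAP (5 mol%), CH2Cl2, 0 °C, on the crude alcohol without delay
Reagents that add atoms: acetic anhydride, CC(=O)OC(C)=O
Why: Nucleophile-catalysed acylation of the secondary alcohol; the C2'–O bond is not broken, so the configuration is retained. Acylation by the acetylpyridinium species should be much faster than attack of the neutral hydroxyl on the twisted, doubly ortho-substituted benzyl ester.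

Step 10
Reactants: 18 benzyl 6-[(2R)-2-acetoxy-13-(benzyloxy)tridecyl]-2,4-bis(benzyloxy)benzoate
Product: 19 6-[(2R)-2-acetoxy-13-hydroxytridecyl]-2,4-dihydroxybenzoic acid
Conditions: H2 (1 atm), Pd/C (10 wt%), EtOAc, 25 °C
Reagents that add atoms: none
Why: Hydrogenolysis of three benzyl ethers and the benzyl ester over palladium. The acetate sits on a homobenzylic carbon and is not cleaved, the stereocentre is untouched, and the neutral aprotic medium at room temperature avoids acyl transfer and decarboxylation.

## Compound list

1 | 1,3,5-trifluorobenzene | Fc1cc(F)cc(F)c1 | starting material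
2 | 1,3-bis(benzyloxy)-5-fluorobenzene | Fc1cc(OCc2ccccc2)cc(OCc2ccccc2)c1 | intermediate
3 | 10-bromodecan-1-ol | OCCCCCCCCCCBr | starting material
4 | {[(10-bromodecyl)oxy]methyl}benzene | BrCCCCCCCCCCOCc1ccccc1 | intermediate
5 | 3-chloro-2-(chloromethyl)prop-1-ene | C=C(CCl)CCl | starting material
6 | [10-(benzyloxy)decyl]magnesium bromide | Br[Mg]CCCCCCCCCCOCc1ccccc1 | intermediate
7 | {[(13-chloro-12-methylidenetridecyl)oxy]methyl}benzene | ClCC(=C)CCCCCCCCCCCOCc1ccccc1 | intermediate
8 | {2-[11-(benzyloxy)undecyl]prop-2-en-1-yl}magnesium chloride | Cl[Mg]CC(=C)CCCCCCCCCCCOCc1ccccc1 | intermediate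
9 | carbon dioxide | O=C=O | starting material
10 | [2,4-bis(benzyloxy)-6-fluorophenyl]lithium | [Li]c1c(F)cc(OCc2ccccc2)cc1OCc1ccccc1 | intermediate
11 | 3,5-bis(benzyloxy)benzyne | C1#CC(OCc2ccccc2)=CC(OCc2ccccc2)=C1 | intermediate
12 | {2,4-bis(benzyloxy)-6-[13-(benzyloxy)-2-methylidenetridecyl]phenyl}magnesium chloride | Cl[Mg]c1c(OCc2ccccc2)cc(OCc2ccccc2)cc1CC(=C)CCCCCCCCCCCOCc1ccccc1 | intermediate
13 | 2,4-bis(benzyloxy)-6-[13-(benzyloxy)-2-methylidenetridecyl]benzoic acid | OC(=O)c1c(OCc2ccccc2)cc(OCc2ccccc2)cc1CC(=C)CCCCCCCCCCCOCc1ccccc1 | intermediate
14 | benzyl 2,4-bis(benzyloxy)-6-[13-(benzyloxy)-2-methylidenetridecyl]benzoate | O=C(OCc1ccccc1)c1c(OCc2ccccc2)cc(OCc2ccccc2)cc1CC(=C)CCCCCCCCCCCOCc1ccccc1 | intermediate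
15 | benzyl 2,4-bis(benzyloxy)-6-[13-(benzyloxy)-2-hydroxy-2-(hydroxymethyl)tridecyl]benzoate (racemic) | O=C(OCc1ccccc1)c1c(OCc2ccccc2)cc(OCc2ccccc2)cc1CC(O)(CO)CCCCCCCCCCCOCc1ccccc1 | intermediate
16 | benzyl 2,4-bis(benzyloxy)-6-[13-(benzyloxy)-2-oxotridecyl]benzoate | O=C(OCc1ccccc1)c1c(OCc2ccccc2)cc(OCc2ccccc2)cc1CC(=O)CCCCCCCCCCCOCc1ccccc1 | intermediate
17 | benzyl 2,4-bis(benzyloxy)-6-[(2R)-13-(benzyloxy)-2-hydroxytridecyl]benzoate | O[C@H](CCCCCCCCCCCOCc1ccccc1)Cc1cc(OCc2ccccc2)cc(OCc2ccccc2)c1C(=O)OCc1ccccc1 | intermediate
18 | benzyl 6-[(2R)-2-acetoxy-13-(benzyloxy)tridecyl]-2,4-bis(benzyloxy)benzoate | CC(=O)O[C@H](CCCCCCCCCCCOCc1ccccc1)Cc1cc(OCc2ccccc2)cc(OCc2ccccc2)c1C(=O)OCc1ccccc1 | intermediate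
19 | 6-[(2R)-2-acetoxy-13-hydroxytridecyl]-2,4-dihydroxybenzoic acid | CC(=O)O[C@H](CCCCCCCCCCCO)Cc1cc(O)cc(O)c1C(=O)O | target

## Step count and least certain steps

Total step count: 10. Longest linear sequence: 9 steps (steps 2–10, from 3 through 4, 7, 8, 13, 14, 16, 17 and 18 to 19); the arene branch (steps 1, 5–10) is shorter.

**Step 5 (key step).**
- What may go wrong: the aryne may be consumed by aryl-metal species, because the valuable reagent 8 can be used only in modest excess. The doubly ortho-substituted arylmagnesium 12 may also be protonated on work-up instead of being carboxylated, since its reaction with CO2 is slowed by the two flanking groups.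
- Fallback: C–C and C–CO2 bond formation are separated. From 2 and 8 the carbomagnesiation is run as before, but 12 is quenched with iodine to give 1,5-bis(benzyloxy)-2-iodo-3-[13-(benzyloxy)-2-methylidenetridecyl]benzene F1. After purification, iodine–lithium exchange with n-BuLi in THF at −78 °C gives the far more nucleophilic {2,4-bis(benzyloxy)-6-[13-(benzyloxy)-2-methylidenetridecyl]phenyl}lithium F2. It is carboxylated with 9 and, after a cold acidic work-up, the route is rejoined at 13.

**Step 4.**
- What may go wrong: Wurtz homocoupling on the magnesium surface, since the allylic chloride 7 is a good electrophile towards 8 as it forms; this lowers the titre of the reagent.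
- Fallback: the organometallic is made without a metal surface. From 7, displacement of chloride with Bu3SnLi gives tributyl{2-[11-(benzyloxy)undecyl]prop-2-en-1-yl}stannane F3. Tin–lithium exchange with n-BuLi in THF at −78 °C gives {2-[11-(benzyloxy)undecyl]prop-2-en-1-yl}lithium F4, and transmetalation with anhydrous MgCl2 returns to the route at 8; the inert tetraalkyltin stays in solution through step 5.

**Step 8.**
- What may go wrong: poor acceptance of the large, lipophilic ketone by the enzyme, or insufficient or reversed facial selectivity, because both arms of the carbonyl are methylene groups. An oxazaborolidine-catalysed (CBS) borane reduction would depend on the same small steric difference and is not relied on.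
- Fallback: asymmetric reduction is replaced by resolution. From 16, NaBH4 in MeOH/THF at −20 °C (acetic acid quench) gives racemic benzyl 2,4-bis(benzyloxy)-6-[13-(benzyloxy)-2-hydroxytridecyl]benzoate F5. Immediate acetylation gives racemic benzyl 6-[2-acetoxy-13-(benzyloxy)tridecyl]-2,4-bis(benzyloxy)benzoate F6. Preparative supercritical-fluid chromatography on a chiral polysaccharide phase separates the enantiomers, and the (R)-enantiomer rejoins the route as 18.

**Step 9.**
- What may go wrong: intramolecular transesterification. Under the basic acylation conditions the C2' hydroxyl may attack the ortho ester carbonyl with loss of benzyl alcohol (lactonisation) before it is acetylated.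
- Fallback: the polarity of the step is reversed, so that the hydroxyl becomes the leaving group and cannot act as a nucleophile. From 16, an enantiocomplementary ketoreductase (Re-face delivery) gives benzyl 2,4-bis(benzyloxy)-6-[(2S)-13-(benzyloxy)-2-hydroxytridecyl]benzoate F7. A Mitsunobu reaction with acetic acid (PPh3, diisopropyl azodicarboxylate, THF, 0 °C) displaces the activated oxygen with inversion and returns to the route at 18.

## Further compounds

F1 | step 5 | 1,5-bis(benzyloxy)-2-iodo-3-[13-(benzyloxy)-2-methylidenetridecyl]benzene | Ic1c(OCc2ccccc2)cc(OCc2ccccc2)cc1CC(=C)CCCCCCCCCCCOCc1ccccc1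
F2 | step 5 | {2,4-bis(benzyloxy)-6-[13-(benzyloxy)-2-methylidenetridecyl]phenyl}lithium | [Li]c1c(OCc2ccccc2)cc(OCc2ccccc2)cc1CC(=C)CCCCCCCCCCCOCc1ccccc1
F3 | step 4 | tributyl{2-[11-(benzyloxy)undecyl]prop-2-en-1-yl}stannane | CCCC[Sn](CCCC)(CCCC)CC(=C)CCCCCCCCCCCOCc1ccccc1
F4 | step 4 | {2-[11-(benzyloxy)undecyl]prop-2-en-1-yl}lithium | [Li]CC(=C)CCCCCCCCCCCOCc1ccccc1
F5 | step 8 | benzyl 2,4-bis(benzyloxy)-6-[13-(benzyloxy)-2-hydroxytridecyl]benzoate (racemic) | OC(CCCCCCCCCCCOCc1ccccc1)Cc1cc(OCc2ccccc2)cc(OCc2ccccc2)c1C(=O)OCc1ccccc1
F6 | step 8 | benzyl 6-[2-acetoxy-13-(benzyloxy)tridecyl]-2,4-bis(benzyloxy)benzoate (racemic) | CC(=O)OC(CCCCCCCCCCCOCc1ccccc1)Cc1cc(OCc2ccccc2)cc(OCc2ccccc2)c1C(=O)OCc1ccccc1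
F7 | step 9 | benzyl 2,4-bis(benzyloxy)-6-[(2S)-13-(benzyloxy)-2-hydroxytridecyl]benzoate | O[C@@H](CCCCCCCCCCCOCc1ccccc1)Cc1cc(OCc2ccccc2)cc(OCc2ccccc2)c1C(=O)OCc1ccccc1
A1 | alternative 1 | benzyl 6-[(2R)-13-(benzyloxy)-2-(tert-butyldimethylsilyloxy)tridecyl]-2,4-dihydroxybenzoate | CC(C)(C)[Si](C)(C)O[C@H](CCCCCCCCCCCOCc1ccccc1)Cc1cc(O)cc(O)c1C(=O)OCc1ccccc1
A2 | alternative 1 | 6-[(6R)-17-(benzyloxy)-6-(tert-butyldimethylsilyloxy)-2,4-dioxoheptadecyl]-2,2-dimethyl-4H-1,3-dioxin-4-one | CC1(C)OC(=O)C=C(CC(=O)CC(=O)C[C@H](O[Si](C)(C)C(C)(C)C)CCCCCCCCCCCOCc2ccccc2)O1
A3 | alternative 2 | benzyl 6-[(2R)-2-acetoxy-13-(benzyloxy)tridecyl]-2,4-bis(benzyloxy)benzoate | CC(=O)O[C@H](CCCCCCCCCCCOCc1ccccc1)Cc1cc(OCc2ccccc2)cc(OCc2ccccc2)c1C(=O)OCc1ccccc1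
A4 | alternative 2 | benzyl 2,4-bis(benzyloxy)-6-(2-oxoethyl)benzoate | O=CCc1cc(OCc2ccccc2)cc(OCc2ccccc2)c1C(=O)OCc1ccccc1
A5 | alternative 2 | [(undec-10-en-1-yloxy)methyl]benzene | C=CCCCCCCCCCOCc1ccccc1
A6 | alternative 2 | benzyl 6-(2-acetoxy-2-bromoethyl)-2,4-bis(benzyloxy)benzoate (racemic) | CC(=O)OC(Br)Cc1cc(OCc2ccccc2)cc(OCc2ccccc2)c1C(=O)OCc1ccccc1
A7 | alternative 3 | benzyl 6-[(2R)-2-acetoxy-13-(benzyloxy)tridecyl]-2,4-dihydroxybenzoate | CC(=O)O[C@H](CCCCCCCCCCCOCc1ccccc1)Cc1cc(O)cc(O)c1C(=O)OCc1ccccc1
A8 | alternative 3 | trimethyl[(2,2-dimethyl-4-methylidene-4H-1,3-dioxin-6-yl)oxy]silane | C=C1C=C(O[Si](C)(C)C)OC(C)(C)O1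
A9 | alternative 3 | benzyl (5R)-5-acetoxy-16-(benzyloxy)hexadec-2-ynoate | CC(=O)O[C@H](CCCCCCCCCCCOCc1ccccc1)CC#CC(=O)OCc1ccccc1
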